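**Retrosynthetic overview**

1. Ring C is disconnected last, at O1–C8a: an (R)-carbinol at C2, from CBS reduction of the C2 ketone, is joined to the ring A bromide without touching the C2–O bond.
2. The strategy rests on ring B, a pentasubstituted catechol. C1' carries the C2–C3–C4 chain, C2' and C3' carry prenyl, C4' and C5' carry oxygen, C6' carries H. The C2'–C3'–C4'–C5' segment is a 4,5-diprenyl-3-silyloxyfuran; C6' and C1' are the two carbons of a terminal ynone.
3. Key disconnection: C5'–C6' and C1'–C2' by furan/ynone [4+2] cycloaddition, then cleavage of the oxygen bridge at C2' and aromatisation, so that the furan oxygen ends as the C5' hydroxyl.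
4. The furan comes from a 3(2H)-furanone (crossed Claisen acylation of silylated hydroxyacetone, C-prenylation, cyclodehydration). The ynone comes from 2-bromo-4-hydroxybenzaldehyde (Wittig reaction to an N-methoxy-N-methyl enamide, alkene hydrogenation, ethynyl addition).
5. Ring order: ring A is bought; furan ring (steps 5 and 6); ring B (step 11); ring C (step 14).

Key step: step 11

Remark: flavan numbering is used (ring B primed). If the silyl group of 21 moves from O4' to O5' during aromatisation, the route is unaffected, because step 12 silylates whichever catechol oxygen is free and both isomers give 22.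

**Fragment 1: the silyloxyfuran**

Step 1
Reactants: 1 hydroxyacetone
Product: 2 1-[(tert-butyldimethylsilyl)oxy]propan-2-one
Conditions: TBSCl, imidazole, CH2Cl2, 0 °C → rt
Reagents that add atoms: tert-butyldimethylsilyl chloride (TBSCl), CC(C)(C)[Si](C)(C)Cl
Why: Imidazole-promoted silyl ether formation at the primary hydroxyl is routine and leaves the ketone untouched.

Step 2
Reactants: 3 4-methylpent-3-enoic acid
Product: 4 1-(1H-imidazol-1-yl)-4-methylpent-3-en-1-one
Conditions: CDI (1.05 equiv), CH2Cl2, rt; quick cold-water wash, dried, used directly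
Reagents that add atoms: 1,1'-carbonyldiimidazole (CDI), O=C(n1ccnc1)n1ccnc1
Why: Carboxyl activation as the N-acylimidazole occurs under neutral conditions that should not move the β,γ-alkene into conjugation, and the wash removes the N–H acid imidazole before the enolate step.

Step 3
Reactants: 2 1-[(tert-butyldimethylsilyl)oxy]propan-2-one; 4 1-(1H-imidazol-1-yl)-4-methylpent-3-en-1-one
Product: 6 1-[(tert-butyldimethylsilyl)oxy]-7-methyloct-6-ene-2,4-dione, via lithium enolate 5 (not isolated)
Conditions: 2 (2.2 equiv), LiN(iPr)2 (2.2 equiv), THF, –78 °C; then 4 (1 equiv), –78 → –40 °C; AcOH quench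
Reagents that add atoms: none
Why: Kinetic deprotonation at –78 °C should take place at the unhindered methyl group and not at the silyloxymethylene, and the lithium enolate is C-acylated by the acylimidazole in a crossed Claisen condensation, the second equivalent of enolate absorbing the acidic diketone proton.

Step 4
Reactants: 6 1-[(tert-butyldimethylsilyl)oxy]-7-methyloct-6-ene-2,4-dione; 7 1-bromo-3-methylbut-2-ene (prenyl bromide)
Product: 8 1-[(tert-butyldimethylsilyl)oxy]-7-methyl-3-(3-methylbut-2-en-1-yl)oct-6-ene-2,4-dione (racemic at C3)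
Conditions: K2CO3 (1.5 equiv), 7 (1.05 equiv), acetone, rt → 40 °C
Reagents that add atoms: none
Why: Only the doubly activated C3–H is removed by carbonate, and the soft diketonate should undergo SN2 C-alkylation with the primary allylic bromide, one equivalent of halide limiting dialkylation.

Step 5
Reactants: 8 1-[(tert-butyldimethylsilyl)oxy]-7-methyl-3-(3-methylbut-2-en-1-yl)oct-6-ene-2,4-dione
Product: 11 4,5-bis(3-methylbut-2-en-1-yl)furan-3(2H)-one, via hydroxy diketone 9 (not isolated), via cyclic hemiketal 10 (not isolated)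
Conditions: 1 M HCl (aq)/THF 1:4, rt
Reagents that add atoms: none
Why: This is the acid-catalysed cyclodehydration of an α'-hydroxy-1,3-diketone: the primary silyl ether is cleaved, the freed hydroxyl adds to the distal C4 ketone to give a five-membered hemiketal, and loss of water through the acidic C–H between the oxygenated carbons gives the vinylogous ester, while dilute acid at room temperature should spare the trisubstituted alkenes.

Step 6
Reactants: 11 4,5-bis(3-methylbut-2-en-1-yl)furan-3(2H)-one
Product: 12 3-[(tert-butyldimethylsilyl)oxy]-4,5-bis(3-methylbut-2-en-1-yl)furan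
Conditions: TBSOTf (1.2 equiv), Et3N (1.5 equiv), CH2Cl2, –78 → 0 °C; filtered through Et3N-deactivated SiO2, used at once
Reagents that add atoms: tert-butyldimethylsilyl trifluoromethanesulfonate (TBSOTf), CC(C)(C)[Si](C)(C)OS(=O)(=O)C(F)(F)F
Why: Soft enolisation and O-silylation at C2 of the furanone is driven by aromatisation to the furan, so silyl enol ether formation should be regioselective for the ring position.

**Fragment 2: the ynone**

Step 7
Reactants: 13 2-bromo-4-hydroxybenzaldehyde
Product: 14 2-bromo-4-[(tert-butyldimethylsilyl)oxy]benzaldehyde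
Conditions: TBSCl, imidazole, DMF, rt
Reagents that add atoms: tert-butyldimethylsilyl chloride (TBSCl), CC(C)(C)[Si](C)(C)Cl
Why: Silyl ether formation on a phenol under imidazole catalysis is routine and masks the acidic hydroxyl for the ylide and Grignard steps.

Step 8
Reactants: 14 2-bromo-4-[(tert-butyldimethylsilyl)oxy]benzaldehyde
Product: 15 (E)-3-{2-bromo-4-[(tert-butyldimethylsilyl)oxy]phenyl}-N-methoxy-N-methylprop-2-enamide
Conditions: Ph3P=CHC(O)N(OMe)Me (1.2 equiv), CH2Cl2, rt
Reagents that add atoms: N-methoxy-N-methyl-2-(triphenylphosphoranylidene)acetamide, CON(C)C(=O)C=P(c1ccccc1)(c1ccccc1)c1ccccc1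
Why: Wittig olefination with a stabilised ylide is neutral, tolerates the aryl silyl ether and bromide, and should give the E-alkene, whose geometry is erased in the next step.

Step 9
Reactants: 15 (E)-3-{2-bromo-4-[(tert-butyldimethylsilyl)oxy]phenyl}-N-methoxy-N-methylprop-2-enamide
Product: 16 3-{2-bromo-4-[(tert-butyldimethylsilyl)oxy]phenyl}-N-methoxy-N-methylpropanamide
Conditions: H2 (3 atm), RhCl(PPh3)3 (5 mol %), THF/t-BuOH 1:1, 40 °C
Reagents that add atoms: none
Why: Homogeneous hydrogenation with RhCl(PPh3)3 should saturate the disubstituted conjugated alkene while leaving the aryl C–Br bond, the N–O bond and the silyl ether intact, which a heterogeneous palladium catalyst would endanger.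

Step 10
Reactants: 16 3-{2-bromo-4-[(tert-butyldimethylsilyl)oxy]phenyl}-N-methoxy-N-methylpropanamide
Product: 18 5-{2-bromo-4-[(tert-butyldimethylsilyl)oxy]phenyl}pent-1-yn-3-one, via magnesium hemiaminal adduct 17 (not isolated)
Conditions: HC≡CMgBr (3 equiv), THF, 0 °C; inverse quench into cold 1 M HCl; used promptly
Reagents that add atoms: ethynylmagnesium bromide, C#C[Mg]Br
Why: In this Weinreb ketone synthesis the chelated tetrahedral adduct stops the addition at the ketone level, and the cold acidic inverse quench protonates the released N,O-dimethylhydroxylamine so that it cannot add to the new ynone.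

**Union and endgame**

Step 11
Reactants: 12 3-[(tert-butyldimethylsilyl)oxy]-4,5-bis(3-methylbut-2-en-1-yl)furan; 18 5-{2-bromo-4-[(tert-butyldimethylsilyl)oxy]phenyl}pent-1-yn-3-one
Product: 21 3-{2-bromo-4-[(tert-butyldimethylsilyl)oxy]phenyl}-1-{4-[(tert-butyldimethylsilyl)oxy]-5-hydroxy-2,3-bis(3-methylbut-2-en-1-yl)phenyl}propan-1-one, via oxanorbornadiene cycloadduct 19 (not isolated), via ring-opened zwitterion 20 (not isolated)
Conditions: 12 (1.5 equiv), 18 (1 equiv), PhMe (1 M), BHT (cat.), Ar, dark, rt → 60 °C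
Reagents that add atoms: none
Why: The electron-rich furan 12 (HOMO largest at the unsubstituted C2, the β-carbon of the silyl enol ether) and the electron-poor ynone 18 (LUMO largest at the terminal carbon) should combine in a normal-demand Diels–Alder reaction that forms C5'–C6' and C1'–C2' and gives oxanorbornadiene 19. In 19 the silyloxy group pushes through C4'=C3' to expel the bridging oxygen from the prenyl-bearing bridgehead C2' (a vinylogous acetal ionisation) to give zwitterion 20, which aromatises by loss of the C5' proton to the alkoxide (keto–enol tautomerisation), leaving the former furan oxygen as the C5' hydroxyl. The closest known reaction type is the cycloaddition of 3-alkoxy- and 3-silyloxyfurans with acetylenic ketones and esters, which gives catechol monoethers by the same opening. Ring B is closed by the [4+2] cycloaddition, both new C–C bonds arising in one six-membered ring-forming event, and no stereocentre results because the two bridgehead centres of 19 are destroyed on aromatisation. The step needs para regiochemistry (acyl-bearing C1' opposite silyloxy-bearing C4'), which the coefficient match of furan C2 with the ynone terminus should secure against the steric pull of the prenyl-bearing furan C5, and it needs opening at C2'–O and not C5'–O, which follows because only that heterolysis gives a cation conjugated with the silyloxy group and stabilised by an alkyl substituent. Running it thermally without acid should protect the prenyl groups, which would cyclise onto a neighbouring free phenol under protic acid.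

Step 12
Reactants: 21 3-{2-bromo-4-[(tert-butyldimethylsilyl)oxy]phenyl}-1-{4-[(tert-butyldimethylsilyl)oxy]-5-hydroxy-2,3-bis(3-methylbut-2-en-1-yl)phenyl}propan-1-one
Product: 22 1-{4,5-bis[(tert-butyldimethylsilyl)oxy]-2,3-bis(3-methylbut-2-en-1-yl)phenyl}-3-{2-bromo-4-[(tert-butyldimethylsilyl)oxy]phenyl}propan-1-one
Conditions: TBSCl, imidazole, DMF, rt
Reagents that add atoms: tert-butyldimethylsilyl chloride (TBSCl), CC(C)(C)[Si](C)(C)Cl
Why: Silyl ether formation on the remaining catechol hydroxyl removes the only acidic O–H, which would otherwise compete as a nucleophile and ligand in the copper-catalysed ring closure.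

Step 13
Reactants: 22 1-{4,5-bis[(tert-butyldimethylsilyl)oxy]-2,3-bis(3-methylbut-2-en-1-yl)phenyl}-3-{2-bromo-4-[(tert-butyldimethylsilyl)oxy]phenyl}propan-1-one
Product: 24 (1R)-1-{4,5-bis[(tert-butyldimethylsilyl)oxy]-2,3-bis(3-methylbut-2-en-1-yl)phenyl}-3-{2-bromo-4-[(tert-butyldimethylsilyl)oxy]phenyl}propan-1-ol, via catecholborate ester 23 (not isolated)
Conditions: (S)-2-methyl-CBS-oxazaborolidine (0.2 equiv), catecholborane (2 equiv), PhMe, –78 → –40 °C; MeOH, then pH 7 buffer
Reagents that add atoms: none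
Why: In this Corey–Bakshi–Shibata reduction the (S)-oxazaborolidine should differentiate the ortho-substituted aryl group (large) from the CH2CH2Ar chain (small) and deliver hydride to the face that gives the (R)-carbinol, as with aryl alkyl ketones in general, and catecholborane at low temperature should not hydroborate the prenyl alkenes.

Step 14
Reactants: 24 (1R)-1-{4,5-bis[(tert-butyldimethylsilyl)oxy]-2,3-bis(3-methylbut-2-en-1-yl)phenyl}-3-{2-bromo-4-[(tert-butyldimethylsilyl)oxy]phenyl}propan-1-ol
Product: 25 (2R)-2-{4,5-bis[(tert-butyldimethylsilyl)oxy]-2,3-bis(3-methylbut-2-en-1-yl)phenyl}-7-[(tert-butyldimethylsilyl)oxy]-3,4-dihydro-2H-chromene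
Conditions: CuI (20 mol %), 1,10-phenanthroline (40 mol %), Cs2CO3 (2 equiv, dried), PhMe, 110 °C, Ar
Reagents that add atoms: none
Why: This Ullmann-type intramolecular O-arylation closes the six-membered ring C by forming O1–C8a between the alkoxide and the aryl bromide on copper, and since the C2–O bond is never broken the (R)-carbinol should become the (2R)-flavan with retention.

Step 15
Reactants: 25 (2R)-2-{4,5-bis[(tert-butyldimethylsilyl)oxy]-2,3-bis(3-methylbut-2-en-1-yl)phenyl}-7-[(tert-butyldimethylsilyl)oxy]-3,4-dihydro-2H-chromene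
Product: 26 (2R)-2-[4,5-dihydroxy-2,3-bis(3-methylbut-2-en-1-yl)phenyl]-3,4-dihydro-2H-chromen-7-ol, (+)-(2R)-kazinol I
Conditions: Bu4NF (4 equiv), AcOH (4 equiv), degassed THF, 0 °C → rt, Ar
Reagents that add atoms: none
Why: Fluoride desilylation removes all three aryl silyl ethers, and the acetic acid buffer and exclusion of air should keep the catechol from oxidation and avoid the protic acid that would cyclise the C3' prenyl group onto the C4' phenol.

**Compound list**

1 | hydroxyacetone | CC(=O)CO | starting material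
2 | 1-[(tert-butyldimethylsilyl)oxy]propan-2-one | CC(=O)CO[Si](C)(C)C(C)(C)C | intermediate
3 | 4-methylpent-3-enoic acid | CC(C)=CCC(=O)O | starting material
4 | 1-(1H-imidazol-1-yl)-4-methylpent-3-en-1-one | CC(C)=CCC(=O)n1ccnc1 | intermediate
5 | lithium 3-[(tert-butyldimethylsilyl)oxy]prop-1-en-2-olate (not isolated) | C=C(O[Li])CO[Si](C)(C)C(C)(C)C | intermediate
6 | 1-[(tert-butyldimethylsilyl)oxy]-7-methyloct-6-ene-2,4-dione | CC(C)=CCC(=O)CC(=O)CO[Si](C)(C)C(C)(C)C | intermediate
7 | 1-bromo-3-methylbut-2-ene (prenyl bromide) | CC(C)=CCBr | starting material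
8 | 1-[(tert-butyldimethylsilyl)oxy]-7-methyl-3-(3-methylbut-2-en-1-yl)oct-6-ene-2,4-dione (racemic) | CC(C)=CCC(=O)C(CC=C(C)C)C(=O)CO[Si](C)(C)C(C)(C)C | intermediate
9 | 1-hydroxy-7-methyl-3-(3-methylbut-2-en-1-yl)oct-6-ene-2,4-dione (racemic, not isolated) | CC(C)=CCC(=O)C(CC=C(C)C)C(=O)CO | intermediate
10 | 5-hydroxy-4,5-bis(3-methylbut-2-en-1-yl)oxolan-3-one (diastereomer mixture, not isolated) | O=C1COC(O)(CC=C(C)C)C1CC=C(C)C | intermediate
11 | 4,5-bis(3-methylbut-2-en-1-yl)furan-3(2H)-one | O=C1COC(CC=C(C)C)=C1CC=C(C)C | intermediate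
12 | 3-[(tert-butyldimethylsilyl)oxy]-4,5-bis(3-methylbut-2-en-1-yl)furan | CC(C)=CCc1occ(O[Si](C)(C)C(C)(C)C)c1CC=C(C)C | intermediate
13 | 2-bromo-4-hydroxybenzaldehyde | O=Cc1ccc(O)cc1Br | starting material
14 | 2-bromo-4-[(tert-butyldimethylsilyl)oxy]benzaldehyde | O=Cc1ccc(O[Si](C)(C)C(C)(C)C)cc1Br | intermediate
15 | (E)-3-{2-bromo-4-[(tert-butyldimethylsilyl)oxy]phenyl}-N-methoxy-N-methylprop-2-enamide | CON(C)C(=O)/C=C/c1ccc(O[Si](C)(C)C(C)(C)C)cc1Br | intermediate
16 | 3-{2-bromo-4-[(tert-butyldimethylsilyl)oxy]phenyl}-N-methoxy-N-methylpropanamide | CON(C)C(=O)CCc1ccc(O[Si](C)(C)C(C)(C)C)cc1Br | intermediate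
17 | bromomagnesium 5-{2-bromo-4-[(tert-butyldimethylsilyl)oxy]phenyl}-3-[methoxy(methyl)amino]pent-1-yn-3-olate (racemic, not isolated) | C#CC(O[Mg]Br)(N(C)OC)CCc1ccc(O[Si](C)(C)C(C)(C)C)cc1Br | intermediate
18 | 5-{2-bromo-4-[(tert-butyldimethylsilyl)oxy]phenyl}pent-1-yn-3-one | C#CC(=O)CCc1ccc(O[Si](C)(C)C(C)(C)C)cc1Br | intermediate
19 | 3-{2-bromo-4-[(tert-butyldimethylsilyl)oxy]phenyl}-1-{5-[(tert-butyldimethylsilyl)oxy]-1,6-bis(3-methylbut-2-en-1-yl)-7-oxabicyclo[2.2.1]hepta-2,5-dien-2-yl}propan-1-one (racemic; bridgeheads joined through O on one face; not isolated) | C12OC(CC=C(C)C)(C(CC=C(C)C)=C1O[Si](C)(C)C(C)(C)C)C(C(=O)CCc3ccc(O[Si](C)(C)C(C)(C)C)cc3Br)=C2 | intermediate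
20 | ring-opened zwitterion: C5' alkoxide, O-silylated C4' oxocarbenium, C1'=C6' and C2'=C3' double bonds (racemic, not isolated) | [O-]C1C=C(C(=O)CCc2ccc(O[Si](C)(C)C(C)(C)C)cc2Br)C(CC=C(C)C)=C(CC=C(C)C)C1=[O+][Si](C)(C)C(C)(C)C | intermediate
21 | 3-{2-bromo-4-[(tert-butyldimethylsilyl)oxy]phenyl}-1-{4-[(tert-butyldimethylsilyl)oxy]-5-hydroxy-2,3-bis(3-methylbut-2-en-1-yl)phenyl}propan-1-one | CC(C)=CCc1c(C(=O)CCc2ccc(O[Si](C)(C)C(C)(C)C)cc2Br)cc(O)c(O[Si](C)(C)C(C)(C)C)c1CC=C(C)C | intermediate
22 | 1-{4,5-bis[(tert-butyldimethylsilyl)oxy]-2,3-bis(3-methylbut-2-en-1-yl)phenyl}-3-{2-bromo-4-[(tert-butyldimethylsilyl)oxy]phenyl}propan-1-one | CC(C)=CCc1c(C(=O)CCc2ccc(O[Si](C)(C)C(C)(C)C)cc2Br)cc(O[Si](C)(C)C(C)(C)C)c(O[Si](C)(C)C(C)(C)C)c1CC=C(C)C | intermediate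
23 | 2-{(1R)-1-{4,5-bis[(tert-butyldimethylsilyl)oxy]-2,3-bis(3-methylbut-2-en-1-yl)phenyl}-3-{2-bromo-4-[(tert-butyldimethylsilyl)oxy]phenyl}propoxy}-1,3,2-benzodioxaborole (not isolated) | CC(C)=CCc1c([C@H](OB2Oc3ccccc3O2)CCc4ccc(O[Si](C)(C)C(C)(C)C)cc4Br)cc(O[Si](C)(C)C(C)(C)C)c(O[Si](C)(C)C(C)(C)C)c1CC=C(C)C | intermediate
24 | (1R)-1-{4,5-bis[(tert-butyldimethylsilyl)oxy]-2,3-bis(3-methylbut-2-en-1-yl)phenyl}-3-{2-bromo-4-[(tert-butyldimethylsilyl)oxy]phenyl}propan-1-ol | CC(C)=CCc1c([C@H](O)CCc2ccc(O[Si](C)(C)C(C)(C)C)cc2Br)cc(O[Si](C)(C)C(C)(C)C)c(O[Si](C)(C)C(C)(C)C)c1CC=C(C)C | intermediate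
25 | (2R)-2-{4,5-bis[(tert-butyldimethylsilyl)oxy]-2,3-bis(3-methylbut-2-en-1-yl)phenyl}-7-[(tert-butyldimethylsilyl)oxy]-3,4-dihydro-2H-chromene | CC(C)=CCc1c([C@H]2CCc3ccc(O[Si](C)(C)C(C)(C)C)cc3O2)cc(O[Si](C)(C)C(C)(C)C)c(O[Si](C)(C)C(C)(C)C)c1CC=C(C)C | intermediate
26 | (2R)-2-[4,5-dihydroxy-2,3-bis(3-methylbut-2-en-1-yl)phenyl]-3,4-dihydro-2H-chromen-7-ol, (+)-(2R)-kazinol I | CC(C)=CCc1c([C@H]2CCc3ccc(O)cc3O2)cc(O)c(O)c1CC=C(C)C | target

**Step count and risk**

Total step count: 15.
Longest linear sequence: 10 steps (1 → 2 → 6 → 8 → 11 → 12 → 21 → 22 → 24 → 25 → 26; the branch from acid 3 through 4 is equally long, and the ynone branch from 13 is 9 steps).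

Steps most likely to fail:

1. Step 11. The cycloaddition may be slower than thermal oligomerisation of the enolisable terminal ynone. Furan C2 may add to the ynone in a conjugate sense without closing the second bond. Steric repulsion between the prenyl-bearing furan carbon and the acyl-bearing alkyne carbon may erode the regiochemistry. The fallback keeps the furan-to-arene construction but uses a small, cheap dienophile in large excess and attaches ring A afterwards. It sets out from 12: cycloaddition and ring opening with excess but-3-yn-2-one (neat or PhMe, rt) should give 1-{4-[(tert-butyldimethylsilyl)oxy]-5-hydroxy-2,3-bis(3-methylbut-2-en-1-yl)phenyl}ethanone F1. Silylation (TBSCl, imidazole, DMF) gives the bis-silyl acetophenone 1-{4,5-bis[(tert-butyldimethylsilyl)oxy]-2,3-bis(3-methylbut-2-en-1-yl)phenyl}ethanone F2. In parallel, aldehyde 14 is reduced (NaBH4, MeOH, 0 °C) to {2-bromo-4-[(tert-butyldimethylsilyl)oxy]phenyl}methanol F3 and converted by an Appel reaction (CBr4, PPh3, CH2Cl2) into [3-bromo-4-(bromomethyl)phenoxy](tert-butyl)dimethylsilane F4. Alkylation of the lithium enolate of F2 (LiN(SiMe3)2, THF, –78 → 0 °C) with F4 gives 22, where the route is rejoined.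

2. Step 14. Coupling of the hindered secondary benzylic alkoxide may be slow, so that base-induced loss of aryl silyl groups, reduction of the C–Br bond, or oxidation of the carbinol back to the ketone (with loss of enantiopurity) compete. The fallback reverses the roles of the partners, with a phenol as nucleophile and the carbinol as electrophile, closing with inversion. It sets out from 22: Miyaura borylation (B2pin2, PdCl2(dppf), KOAc, dioxane, 80 °C) should give the pinacol boronate 1-{4,5-bis[(tert-butyldimethylsilyl)oxy]-2,3-bis(3-methylbut-2-en-1-yl)phenyl}-3-{4-[(tert-butyldimethylsilyl)oxy]-2-(4,4,5,5-tetramethyl-1,3,2-dioxaborolan-2-yl)phenyl}propan-1-one F5. Oxidation (NaBO3·4H2O, THF/H2O, rt) gives the phenol 1-{4,5-bis[(tert-butyldimethylsilyl)oxy]-2,3-bis(3-methylbut-2-en-1-yl)phenyl}-3-{4-[(tert-butyldimethylsilyl)oxy]-2-hydroxyphenyl}propan-1-one F6. CBS reduction with the (R)-oxazaborolidine and catecholborane gives the (S)-carbinol 2-{(3S)-3-{4,5-bis[(tert-butyldimethylsilyl)oxy]-2,3-bis(3-methylbut-2-en-1-yl)phenyl}-3-hydroxypropyl}-5-[(tert-butyldimethylsilyl)oxy]phenol F7. Mitsunobu cyclisation (PPh3, DIAD, THF, 0 °C) with inversion at C2 gives 25, where the route is rejoined.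

3. Step 3. Proton transfer from the acidic β,γ-unsaturated acyl donor to the enolate may compete with C-acylation and move the alkene into conjugation, and equilibration of the enolate toward the silyloxymethylene side would give the regioisomeric diketone. The fallback replaces acylation by aldol addition, which is faster than proton transfer at low temperature, followed by oxidation. It sets out from 4 and 2: reduction of 4 (i-Bu2AlH, CH2Cl2, –78 °C) should give 4-methylpent-3-enal F8, used crude. Addition of lithium enolate 5 (from 2, LiN(iPr)2, THF, –78 °C) gives the aldol 1-[(tert-butyldimethylsilyl)oxy]-4-hydroxy-7-methyloct-6-en-2-one F9. Dess–Martin oxidation (NaHCO3, CH2Cl2) gives 6, where the route is rejoined.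

Further compounds
F1 | step 11 | 1-{4-[(tert-butyldimethylsilyl)oxy]-5-hydroxy-2,3-bis(3-methylbut-2-en-1-yl)phenyl}ethanone | CC(=O)c1cc(O)c(O[Si](C)(C)C(C)(C)C)c(CC=C(C)C)c1CC=C(C)C
F2 | step 11 | 1-{4,5-bis[(tert-butyldimethylsilyl)oxy]-2,3-bis(3-methylbut-2-en-1-yl)phenyl}ethanone | CC(=O)c1cc(O[Si](C)(C)C(C)(C)C)c(O[Si](C)(C)C(C)(C)C)c(CC=C(C)C)c1CC=C(C)C
F3 | step 11 | {2-bromo-4-[(tert-butyldimethylsilyl)oxy]phenyl}methanol | OCc1ccc(O[Si](C)(C)C(C)(C)C)cc1Br
F4 | step 11 | [3-bromo-4-(bromomethyl)phenoxy](tert-butyl)dimethylsilane | BrCc1ccc(O[Si](C)(C)C(C)(C)C)cc1Br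
F5 | step 14 | 1-{4,5-bis[(tert-butyldimethylsilyl)oxy]-2,3-bis(3-methylbut-2-en-1-yl)phenyl}-3-{4-[(tert-butyldimethylsilyl)oxy]-2-(4,4,5,5-tetramethyl-1,3,2-dioxaborolan-2-yl)phenyl}propan-1-one | CC(C)=CCc1c(C(=O)CCc2ccc(O[Si](C)(C)C(C)(C)C)cc2B3OC(C)(C)C(C)(C)O3)cc(O[Si](C)(C)C(C)(C)C)c(O[Si](C)(C)C(C)(C)C)c1CC=C(C)C
F6 | step 14 | 1-{4,5-bis[(tert-butyldimethylsilyl)oxy]-2,3-bis(3-methylbut-2-en-1-yl)phenyl}-3-{4-[(tert-butyldimethylsilyl)oxy]-2-hydroxyphenyl}propan-1-one | CC(C)=CCc1c(C(=O)CCc2ccc(O[Si](C)(C)C(C)(C)C)cc2O)cc(O[Si](C)(C)C(C)(C)C)c(O[Si](C)(C)C(C)(C)C)c1CC=C(C)C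
F7 | step 14 | 2-{(3S)-3-{4,5-bis[(tert-butyldimethylsilyl)oxy]-2,3-bis(3-methylbut-2-en-1-yl)phenyl}-3-hydroxypropyl}-5-[(tert-butyldimethylsilyl)oxy]phenol | CC(C)=CCc1c([C@@H](O)CCc2ccc(O[Si](C)(C)C(C)(C)C)cc2O)cc(O[Si](C)(C)C(C)(C)C)c(O[Si](C)(C)C(C)(C)C)c1CC=C(C)C
F8 | step 3 | 4-methylpent-3-enal | CC(C)=CCC=O
F9 | step 3 | 1-[(tert-butyldimethylsilyl)oxy]-4-hydroxy-7-methyloct-6-en-2-one (racemic) | CC(C)=CCC(O)CC(=O)CO[Si](C)(C)C(C)(C)C
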